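**Retrosynthetic overview**
1. Target 17 ⇐ 16 (remove two MOM ethers) ⇐ prenyl ether 13 by para-Claisen (Claisen–Cope); the prenyl group lands para to the oxygen that carried it, i.e. between OMe and the 4-oxygen.
2. 13 ⇐ 9 ⇐ 8: on the symmetrical ring B the para-OH is masked as MOM, one chelated ortho-OH is methylated and the other is O-prenylated.
3. 8 ⇐ 6: ring B is the only ring made (ring A is bought as methyl vanillate); it forms by methoxide opening of the pyrone and intramolecular Claisen closure of the triketo ester.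
4. 6 ⇐ 3 + 4: the key C–C bond is an intermolecular (crossed) Claisen condensation of the triacetic acid lactone dianion with the aryl ester; the new ArCO–CH2 bond becomes the benzophenone C(=O)–C(ring B) bond.

Assumption: the target has no stereocentre and no E/Z-defined alkene, so "single enantiomer" is taken as the achiral compound drawn.

**Route**

Step 1
Reactants: 1 methyl vanillate (methyl 4-hydroxy-3-methoxybenzoate); 2 chloromethyl methyl ether
Product: 3 methyl 3-methoxy-4-(methoxymethoxy)benzoate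
Conditions: MOMCl (1.3 equiv), K2CO3, acetone, 0 °C → rt
Reagents that add atoms: chloromethyl methyl ether (2), COCCl
Why: Williamson-type O-alkylation (MOM protection) of the only acidic OH masks the phenol against the strong base of step 2.

Step 2
Reactants: 3 methyl 3-methoxy-4-(methoxymethoxy)benzoate; 4 4-hydroxy-6-methyl-2H-pyran-2-one (triacetic acid lactone)
Product: 6 4-hydroxy-6-{2-[3-methoxy-4-(methoxymethoxy)phenyl]-2-oxoethyl}-2H-pyran-2-one, via dilithiated pyrone 5 (not isolated)
Conditions: 4, LDA (3.2 equiv), THF/DMPU, −78 → −20 °C; then 3, −20 °C → rt; then cold 1 M HCl to pH 3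
Reagents that add atoms: none
Why: Crossed Claisen condensation, in which the 6-CH2 carbanion of the pyrone dianion attacks the non-enolisable aryl ester and the third equivalent of base deprotonates the β-dicarbonyl product to drive the equilibrium.

Step 3
Reactants: 6 4-hydroxy-6-{2-[3-methoxy-4-(methoxymethoxy)phenyl]-2-oxoethyl}-2H-pyran-2-one
Product: 8 [3-methoxy-4-(methoxymethoxy)phenyl](2,4,6-trihydroxyphenyl)methanone, via triketo ester magnesium chelate 7 (not isolated)
Conditions: Mg(OMe)2 (5 equiv), MeOH, reflux; then cold 1 M HCl to pH 3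
Reagents that add atoms: none
Why: Methoxide opens the lactone to the Mg-chelated 3,5,7-triketo ester, whose C6 carbanion closes onto the ester (intramolecular Claisen, Dieckmann-type) and enolisation aromatises ring B; the electron-rich aryl ketone is a poor acceptor for the competing aldol mode.

Step 4
Reactants: 8 [3-methoxy-4-(methoxymethoxy)phenyl](2,4,6-trihydroxyphenyl)methanone; 2 chloromethyl methyl ether
Product: 9 [2,6-dihydroxy-4-(methoxymethoxy)phenyl][3-methoxy-4-(methoxymethoxy)phenyl]methanone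
Conditions: MOMCl (1.05 equiv), K2CO3, acetone, 0 °C
Reagents that add atoms: chloromethyl methyl ether (2), COCCl
Why: Selective Williamson-type MOM protection, because the 4-OH (para to C=O, most acidic, not hydrogen-bonded) reacts first while both ortho OH groups are deactivated by chelation to the carbonyl.

Step 5
Reactants: 9 [2,6-dihydroxy-4-(methoxymethoxy)phenyl][3-methoxy-4-(methoxymethoxy)phenyl]methanone; 10 dimethyl sulfate
Product: 11 [2-hydroxy-6-methoxy-4-(methoxymethoxy)phenyl][3-methoxy-4-(methoxymethoxy)phenyl]methanone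
Conditions: Me2SO4 (1.05 equiv), K2CO3, acetone, rt → 40 °C
Reagents that add atoms: dimethyl sulfate (10), COS(=O)(=O)OC
Why: Williamson O-methylation of one of two symmetry-equivalent chelated OH groups; after the first methylation the remaining OH is locked in a strong hydrogen bond and reacts much more slowly, so the reaction stops at the mono-ether.

Step 6
Reactants: 11 [2-hydroxy-6-methoxy-4-(methoxymethoxy)phenyl][3-methoxy-4-(methoxymethoxy)phenyl]methanone; 12 3-methylbut-2-en-1-ol (prenol)
Product: 13 {2-methoxy-4-(methoxymethoxy)-6-[(3-methylbut-2-en-1-yl)oxy]phenyl}[3-methoxy-4-(methoxymethoxy)phenyl]methanone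
Conditions: prenol, PPh3, DIAD, THF, 0 °C → rt
Reagents that add atoms: 3-methylbut-2-en-1-ol (12), CC(C)=CCO
Why: Mitsunobu etherification alkylates the acidic chelated phenol at the primary carbon of prenol under neutral conditions and avoids the C-alkylation that competes with prenyl bromide and base.

Step 7
Reactants: 13 {2-methoxy-4-(methoxymethoxy)-6-[(3-methylbut-2-en-1-yl)oxy]phenyl}[3-methoxy-4-(methoxymethoxy)phenyl]methanone
Product: 16 [6-hydroxy-2-methoxy-4-(methoxymethoxy)-3-(3-methylbut-2-en-1-yl)phenyl][3-methoxy-4-(methoxymethoxy)phenyl]methanone, via ortho-dienone 14 (not isolated), via para-dienone 15 (not isolated)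
Conditions: PhNEt2, 200 °C, sealed tube, Ar
Reagents that add atoms: none
Why: Aromatic Claisen rearrangement to the free ortho carbon gives a hindered 1,1-dimethylallyl dienone that undergoes Cope rearrangement to the para carbon (between OMe and OMOM) and tautomerises (para-Claisen–Cope), leaving a normal prenyl group para to the freed OH.

Step 8
Reactants: 16 [6-hydroxy-2-methoxy-4-(methoxymethoxy)-3-(3-methylbut-2-en-1-yl)phenyl][3-methoxy-4-(methoxymethoxy)phenyl]methanone
Product: 17 [4,6-dihydroxy-2-methoxy-3-(3-methylbut-2-en-1-yl)phenyl](4-hydroxy-3-methoxyphenyl)methanone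
Conditions: HCl (cat., 3 M aq), MeOH, rt
Reagents that add atoms: none
Why: Mild acid-catalysed acetal exchange with methanol (MOM cleavage) frees both phenols without hydrating or cyclising the prenyl group.

**Compound list**
1 | methyl vanillate (methyl 4-hydroxy-3-methoxybenzoate) | COC(=O)c1ccc(O)c(OC)c1 | starting material
2 | chloromethyl methyl ether | COCCl | starting material
3 | methyl 3-methoxy-4-(methoxymethoxy)benzoate | COC(=O)c1ccc(OCOC)c(OC)c1 | intermediate
4 | 4-hydroxy-6-methyl-2H-pyran-2-one (triacetic acid lactone) | CC1=CC(O)=CC(=O)O1 | starting material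
5 | dilithium salt of 4 (4-oxide and 6-CH2 carbanion) | [Li+].[Li+].[CH2-]C1=CC([O-])=CC(=O)O1 | intermediate
6 | 4-hydroxy-6-{2-[3-methoxy-4-(methoxymethoxy)phenyl]-2-oxoethyl}-2H-pyran-2-one | O=C(CC1=CC(O)=CC(=O)O1)c1ccc(OCOC)c(OC)c1 | intermediate
7 | methyl 7-[3-methoxy-4-(methoxymethoxy)phenyl]-3,5,7-trioxoheptanoate (present as its magnesium chelate, drawn neutral) | COC(=O)CC(=O)CC(=O)CC(=O)c1ccc(OCOC)c(OC)c1 | intermediate
8 | [3-methoxy-4-(methoxymethoxy)phenyl](2,4,6-trihydroxyphenyl)methanone | O=C(c1ccc(OCOC)c(OC)c1)c1c(O)cc(O)cc1O | intermediate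
9 | [2,6-dihydroxy-4-(methoxymethoxy)phenyl][3-methoxy-4-(methoxymethoxy)phenyl]methanone | O=C(c1ccc(OCOC)c(OC)c1)c1c(O)cc(OCOC)cc1O | intermediate
10 | dimethyl sulfate | COS(=O)(=O)OC | starting material
11 | [2-hydroxy-6-methoxy-4-(methoxymethoxy)phenyl][3-methoxy-4-(methoxymethoxy)phenyl]methanone | COc1cc(OCOC)cc(O)c1C(=O)c1ccc(OCOC)c(OC)c1 | intermediate
12 | 3-methylbut-2-en-1-ol (prenol) | CC(C)=CCO | starting material
13 | {2-methoxy-4-(methoxymethoxy)-6-[(3-methylbut-2-en-1-yl)oxy]phenyl}[3-methoxy-4-(methoxymethoxy)phenyl]methanone | COc1cc(OCOC)cc(OCC=C(C)C)c1C(=O)c1ccc(OCOC)c(OC)c1 | intermediate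
14 | 3-methoxy-2-[3-methoxy-4-(methoxymethoxy)benzoyl]-5-(methoxymethoxy)-6-(2-methylbut-3-en-2-yl)cyclohexa-2,4-dien-1-one | O=C1C(C(=O)c2ccc(OCOC)c(OC)c2)=C(OC)C=C(OCOC)C1C(C)(C)C=C | intermediate
15 | 3-methoxy-2-[3-methoxy-4-(methoxymethoxy)benzoyl]-5-(methoxymethoxy)-4-(3-methylbut-2-en-1-yl)cyclohexa-2,5-dien-1-one | O=C1C(C(=O)c2ccc(OCOC)c(OC)c2)=C(OC)C(CC=C(C)C)C(OCOC)=C1 | intermediate
16 | [6-hydroxy-2-methoxy-4-(methoxymethoxy)-3-(3-methylbut-2-en-1-yl)phenyl][3-methoxy-4-(methoxymethoxy)phenyl]methanone | COc1c(CC=C(C)C)c(OCOC)cc(O)c1C(=O)c1ccc(OCOC)c(OC)c1 | intermediate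
17 | [4,6-dihydroxy-2-methoxy-3-(3-methylbut-2-en-1-yl)phenyl](4-hydroxy-3-methoxyphenyl)methanone | COc1cc(C(=O)c2c(O)cc(O)c(CC=C(C)C)c2OC)ccc1O | target

**Totals**
Total step count: 8. Longest linear sequence: 8 steps (1 → 17); triacetic acid lactone 4 enters unmodified in step 2.

**Three steps most likely to fail**

Step 3 (the triketo ester may close in the aldol mode to a resorcylate instead of giving 8). Fallback: ring B is taken ready-made. Setting out from 1, saponification (NaOH, aq MeOH, then HCl) gives vanillic acid F1. Friedel–Crafts C-acylation of commercial phloroglucinol with it in Eaton's reagent (P2O5/MeSO3H, 70 °C) gives (4-hydroxy-3-methoxyphenyl)(2,4,6-trihydroxyphenyl)methanone F2. MOMCl (2.1 equiv), K2CO3, acetone, 0 °C then protects the two non-chelated hydroxyls, and the sequence comes back to the route at 9.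

Step 4 (mono-MOM protection of the triol may give mixtures with the bis-ether). Fallback: the para oxygen is protected before ring B exists. Setting out from 4, MOMCl/K2CO3 in acetone gives 4-(methoxymethoxy)-6-methyl-2H-pyran-2-one F3. Lateral lithiation at the 6-methyl group (LDA 2.2 equiv, THF, −78 °C) and Claisen condensation with 3 gives 4-(methoxymethoxy)-6-{2-[3-methoxy-4-(methoxymethoxy)phenyl]-2-oxoethyl}-2H-pyran-2-one F4. Mg(OMe)2 in refluxing MeOH opens and recloses this as in step 3, and the sequence comes back to the route at 9 directly.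

Step 7 (the ortho-dienone may enolise to the 1,1-dimethylallyl isomer instead of undergoing the Cope shift). Fallback: the prenyl group is delivered by an ortho-Claisen rearrangement from the oxygen that later becomes the methoxy group, whose other ortho position is blocked by the aroyl group. Setting out from 8, MOMCl (2.2 equiv)/K2CO3 gives [2-hydroxy-4,6-bis(methoxymethoxy)phenyl][3-methoxy-4-(methoxymethoxy)phenyl]methanone F5. Alkylation with 3-chloro-3-methylbut-1-yne (K2CO3, KI, CuI cat., acetone, reflux) gives {2,4-bis(methoxymethoxy)-6-[(2-methylbut-3-yn-2-yl)oxy]phenyl}[3-methoxy-4-(methoxymethoxy)phenyl]methanone F6. Lindlar semi-hydrogenation (H2, quinoline, EtOAc) gives {2,4-bis(methoxymethoxy)-6-[(2-methylbut-3-en-2-yl)oxy]phenyl}[3-methoxy-4-(methoxymethoxy)phenyl]methanone F7. Heating in toluene at 110 °C gives, by [3,3] shift, [2-hydroxy-4,6-bis(methoxymethoxy)-3-(3-methylbut-2-en-1-yl)phenyl][3-methoxy-4-(methoxymethoxy)phenyl]methanone F8. Me2SO4/K2CO3 in refluxing acetone gives [2-methoxy-4,6-bis(methoxymethoxy)-3-(3-methylbut-2-en-1-yl)phenyl][3-methoxy-4-(methoxymethoxy)phenyl]methanone F9. HCl/MeOH at rt removes the three MOM groups, and the sequence comes back to the route at 17.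

**Further compounds**
F1 | step 3 | vanillic acid (4-hydroxy-3-methoxybenzoic acid) | COc1cc(C(=O)O)ccc1O
F2 | step 3 | (4-hydroxy-3-methoxyphenyl)(2,4,6-trihydroxyphenyl)methanone | COc1cc(C(=O)c2c(O)cc(O)cc2O)ccc1O
F3 | step 4 | 4-(methoxymethoxy)-6-methyl-2H-pyran-2-one | CC1=CC(OCOC)=CC(=O)O1
F4 | step 4 | 4-(methoxymethoxy)-6-{2-[3-methoxy-4-(methoxymethoxy)phenyl]-2-oxoethyl}-2H-pyran-2-one | O=C(CC1=CC(OCOC)=CC(=O)O1)c1ccc(OCOC)c(OC)c1
F5 | step 7 | [2-hydroxy-4,6-bis(methoxymethoxy)phenyl][3-methoxy-4-(methoxymethoxy)phenyl]methanone | COCOc1cc(O)c(C(=O)c2ccc(OCOC)c(OC)c2)c(OCOC)c1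
F6 | step 7 | {2,4-bis(methoxymethoxy)-6-[(2-methylbut-3-yn-2-yl)oxy]phenyl}[3-methoxy-4-(methoxymethoxy)phenyl]methanone | COCOc1cc(OC(C)(C)C#C)c(C(=O)c2ccc(OCOC)c(OC)c2)c(OCOC)c1
F7 | step 7 | {2,4-bis(methoxymethoxy)-6-[(2-methylbut-3-en-2-yl)oxy]phenyl}[3-methoxy-4-(methoxymethoxy)phenyl]methanone | COCOc1cc(OC(C)(C)C=C)c(C(=O)c2ccc(OCOC)c(OC)c2)c(OCOC)c1
F8 | step 7 | [2-hydroxy-4,6-bis(methoxymethoxy)-3-(3-methylbut-2-en-1-yl)phenyl][3-methoxy-4-(methoxymethoxy)phenyl]methanone | COCOc1cc(OCOC)c(C(=O)c2ccc(OCOC)c(OC)c2)c(O)c1CC=C(C)C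
F9 | step 7 | [2-methoxy-4,6-bis(methoxymethoxy)-3-(3-methylbut-2-en-1-yl)phenyl][3-methoxy-4-(methoxymethoxy)phenyl]methanone | COCOc1cc(OCOC)c(C(=O)c2ccc(OCOC)c(OC)c2)c(OC)c1CC=C(C)C
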